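All runs stem from a simulated flask from invented constants.

In a one-step world L and Z meet on D and leave as E, the rate runs as c_D·c_L·c_Z, and the job is to find what that product reduces to for these flasks.

| flask | L | Z | D | remark | time |
|---|---|---|---|---|---|
| grey | 0.50 mM | 0.55 mM | 0.050 µM | the very flask that is asked about, followed so far |  |
| violet | 0.50 mM | 0.55 mM | 0.075 µM | run made earlier |  |
| flask | 0.50 mM | 0.550 mM | 0.050 µM |  | 2.0 min |

| run | time / s | E / % | L / % |
|---|---|---|---|
| grey | 10.0 | 13 | 91 |
| grey | 15.0 | 12 | 91 |
| grey | 25.0 | 20 | 79 |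
| grey | 40.0 | 27 | 74 |
| violet | 25.0 | 27 | 73 |
| violet | 50.0 | 43 | 57 |
| violet | 80.0 | 53 | 46 |
| violet | 90.0 | 54 | 44 |
| violet | 120 | 59 | 38 |

(readings scatter by 1.5 percentage points)



1. concentration of E at 2.0 min, in mM
2. concentration of L at 2.0 min, in mM

By charge L is the limiting reagent, put in at less than Z, and the ratio of Z to L is 1.10 in both runs, so in this one-step world c_Z follows c_L and the rate goes nearly as c_D·c_L². The readings support first order in c_D, since grey at 40.0 s shows E 27%, as violet does at 25.0 s, with a ratio of c_D·t of 1.07.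

My rule of thumb follows: at these charges of L and Z, with y the fraction of L left, the reach, the reciprocal of y less one, grows in proportion to c_D·t. The last violet reading, y = 38% at 120 s, reads as a reach of 1.63, with the scatter of that reading in it. The flask has 0.667 of that violet c_D·t, so I reckon its reach at 1.09, which puts my estimate of L at 0.239 mM and of E at 0.261 mM. That ratio is also the border: the flask stands below 1, among the readings, and above 1 I extrapolate.

The forecast gives E 0.262 mM and L 0.235 mM, a little apart from my L, on this ground: “So rate is proportional to D.”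

The flask gives E 0.249 mM and L 0.251 mM.

    L + D ⇌ X (K = 1900 L mol⁻¹, k = 4.30 × 10⁶ L mol⁻¹ s⁻¹)
    Z + X ⇌ Q (K = 1700 L mol⁻¹, k = 3.60 × 10⁶ L mol⁻¹ s⁻¹)
    Q → D + E (k = 380 s⁻¹)
    Z ⇌ J (K = 1.30, k = 0.0160 s⁻¹)

In the flask at that time Z stands unbound at 21% of its charge, less than L unbound at 50%, while the E made, taken one for one from Z, accounts for a fall to 54.7%, and J stands at 0.186 mM. The neighbour charged with 1.3 × 10⁻⁴ mM of D lies past the border, at a ratio of 1.73, so by the rule its reach comes to 2.82 and its L to 26.2%, and that neighbour holds 24.5% of the L charged.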